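**Retrosynthetic overview**

1. Rings: A = methoxybenzene, B = lactam, C = five-membered O-ring across the peri positions, D = naphthalene ring with the free OH, E = naphthalene ring with CH3. The last disconnections are O-desilylation and the spiro C–O bond of ring C, closed by a chiral phosphoric acid-catalysed N,O-ketalisation of a 3-hydroxylactam that sets the only stereocenter.
2. Key disconnection: the bond between the lactam carbonyl carbon and the ring A carbon ortho to the spiro carbon. Ring B is closed by an aryllithium attacking an N-bound oxazolidin-2-one, which is opened in the same event.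
3. Enabling feature: the lactam N carries both the C=O carbon and the CH2CH2O chain, which together are the atoms of an oxazolidin-2-one (used as a temporary ring). Ring A has only one free position ortho to the spiro carbon (the other bears OMe). The future spiro carbon is kept one oxidation level lower (C–H) through the key step and is oxygenated afterwards.
4. The oxazolidinone precursor comes from a three-component amidoalkylation of naphthol 6, aldehyde 7 and oxazolidin-2-one 8, which forms the C–C bond at C8 of the naphthalene and the C–N bond.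
5. Ring order: ring E by benzannulation (step 2), ring B (step 6), ring C (step 9); rings A and D are bought.

Key step: step 6

Assumption: the sense of induction of the phosphoric acid in step 9 cannot be fixed on paper; the TRIP enantiomer is to be chosen so that the (R)-ketal predominates.

**Route**

Step 1
Reactants: 1 1-[4-(benzyloxy)phenyl]propan-2-one; 2 triethyl phosphonoacetate
Product: 4 4-[4-(benzyloxy)phenyl]-3-methylbut-2-enoic acid (mixture of double-bond isomers), via ethyl ester 3 (not isolated)
Conditions: NaH, THF, 0 °C → rt; then NaOH, EtOH/H2O, reflux; HCl work-up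
Reagents that add atoms: sodium hydroxide [Na+].[OH-]
Why: A Horner–Wadsworth–Emmons olefination of the ketone followed by saponification in the same flask should give the unsaturated acid as a mixture of double-bond isomers that all converge in step 2; no stereocenter is formed.

Step 2
Reactants: 4 4-[4-(benzyloxy)phenyl]-3-methylbut-2-enoic acid
Product: 5 7-(benzyloxy)-3-methylnaphthalen-1-yl acetate
Conditions: Ac2O, NaOAc, 140 °C
Reagents that add atoms: acetic anhydride CC(=O)OC(C)=O
Why: The mixed anhydride should give a dienylketene that closes onto the arene by 6π-electrocyclisation (the benzannulation used after Stobbe condensations, ring E), and the new naphthol is acetylated in situ, which leaves the two naphthalene oxygens differentiated.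

Step 3
Reactants: 5 7-(benzyloxy)-3-methylnaphthalen-1-yl acetate
Product: 6 7-hydroxy-3-methylnaphthalen-1-yl acetate
Conditions: H2 (1 atm), Pd/C (10 wt%), EtOAc, rt
Reagents that add atoms: none
Why: Hydrogenolysis of the benzyl ether should leave the aryl acetate untouched and free only the 7-hydroxyl, so that its ortho alpha position C8 becomes the single strongly activated carbon of the naphthalene.

Step 4
Reactants: 6 7-hydroxy-3-methylnaphthalen-1-yl acetate; 7 2-bromo-6-methoxybenzaldehyde; 8 1,3-oxazolidin-2-one
Product: 9 8-[(2-bromo-6-methoxyphenyl)(2-oxo-1,3-oxazolidin-3-yl)methyl]-7-hydroxy-3-methylnaphthalen-1-yl acetate (racemic)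
Conditions: TsOH·H2O (10 mol%), 4 Å MS, ClCH2CH2Cl, 80 °C
Reagents that add atoms: none
Why: Acid-catalysed three-component amidoalkylation of a 2-naphthol (Betti-type): the aldehyde is attacked by C8, the ortho-quinone methide formed by dehydration is trapped by the N–H of the cyclic carbamate, the acetylated ring E stays unreactive, and the benzhydrylic stereocenter forms as a racemate that is destroyed later.

Step 5
Reactants: 9 8-[(2-bromo-6-methoxyphenyl)(2-oxo-1,3-oxazolidin-3-yl)methyl]-7-hydroxy-3-methylnaphthalen-1-yl acetate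
Product: 11 3-{[2,8-bis(benzyloxy)-6-methylnaphthalen-1-yl](2-bromo-6-methoxyphenyl)methyl}-1,3-oxazolidin-2-one (racemic), via naphthalenediol 10 (not isolated)
Conditions: K2CO3, MeOH, rt; solvent exchange; BnBr, K2CO3, n-Bu4NI (cat.), DMF, rt
Reagents that add atoms: benzyl bromide BrCc1ccccc1
Why: Methanolysis of the aryl acetate and Williamson benzylation of both naphthols in one flask should give a substrate without acidic protons or ester electrophiles for the organolithium step.

Step 6
Reactants: 11 3-{[2,8-bis(benzyloxy)-6-methylnaphthalen-1-yl](2-bromo-6-methoxyphenyl)methyl}-1,3-oxazolidin-2-one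
Product: 14 3-[2,8-bis(benzyloxy)-6-methylnaphthalen-1-yl]-2-[2-(tert-butyldimethylsilyloxy)ethyl]-4-methoxyisoindolin-1-one (racemic), via aryllithium 12 (not isolated), via lithium alkoxide 13 (not isolated)
Conditions: t-BuLi (2.1 equiv), THF, −78 °C → −40 °C; then TBSOTf (1.2 equiv), −78 °C → 0 °C
Reagents that add atoms: tert-butyllithium [Li]C(C)(C)C; tert-butyldimethylsilyl trifluoromethanesulfonate CC(C)(C)[Si](C)(C)OS(=O)(=O)C(F)(F)F
Why: Br/Li exchange with t-BuLi at −78 °C is faster than deprotonation of the benzhydrylic C–H and unmasks an aryl anion at the only ring A position ortho to the benzhydrylic carbon that is not blocked by OMe; this aryllithium adds to the carbonyl of the cyclic carbamate, and the tetrahedral intermediate collapses by expelling the ring alkoxide, so that the oxazolidinone opens as the lactam forms. The closest known reaction type is the Parham cyclisation of aryllithiums onto internal carbamates, here with the leaving alkoxide kept on nitrogen as the 2-oxyethyl arm. Ring B is closed in a 5-exo-trig mode by attack of the aryl carbon on the C=O carbon. No stereocenter is formed; the benzhydrylic center stays racemic and is erased in steps 7 to 9. The step needs site selectivity for one arene carbon and chemoselectivity for the carbamate: the bromine fixes the site, and the substrate carries no other electrophile or acidic O–H (both naphthols are benzylated, the acetate is gone). The liberated lithium alkoxide is silylated in the same flask, which caps the only oxygen that could later compete with the peri-hydroxyl for the spiro carbon.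

Step 7
Reactants: 14 3-[2,8-bis(benzyloxy)-6-methylnaphthalen-1-yl]-2-[2-(tert-butyldimethylsilyloxy)ethyl]-4-methoxyisoindolin-1-one
Product: 17 3-[2,8-bis(benzyloxy)-6-methylnaphthalen-1-yl]-2-[2-(tert-butyldimethylsilyloxy)ethyl]-3-hydroxy-4-methoxyisoindolin-1-one (racemic), via potassium carbanion 15 (not isolated), via hydroperoxide 16 (not isolated)
Conditions: KN(SiMe3)2 (1.3 equiv), THF, −78 °C; O2 (1 atm), P(OEt)3 (2 equiv), −78 °C → −20 °C
Reagents that add atoms: potassium bis(trimethylsilyl)amide C[Si](C)(C)N([K])[Si](C)(C)C; dioxygen O=O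
Why: Deprotonation of the doubly benzylic, lactam-activated C3–H and oxygenation of the carbanion with O2/P(OEt)3 (enolate-type hydroxylation, well known for 3-arylisoindolinones) should raise the future spiro carbon to the ketone oxidation level; the carbinol center is racemic and is ionised in step 9.

Step 8
Reactants: 17 3-[2,8-bis(benzyloxy)-6-methylnaphthalen-1-yl]-2-[2-(tert-butyldimethylsilyloxy)ethyl]-3-hydroxy-4-methoxyisoindolin-1-one
Product: 18 2-[2-(tert-butyldimethylsilyloxy)ethyl]-3-(2,8-dihydroxy-6-methylnaphthalen-1-yl)-3-hydroxy-4-methoxyisoindolin-1-one (racemic)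
Conditions: H2 (1 atm), Pd/C (10 wt%), NaHCO3, EtOAc, rt; crude product used at once, no silica gel
Reagents that add atoms: none
Why: Hydrogenolysis of both benzyl ethers under buffered neutral conditions should free the two naphthols without ionising the hydroxylactam, the silyl ether and the aryl methyl ether being inert.

Step 9
Reactants: 18 2-[2-(tert-butyldimethylsilyloxy)ethyl]-3-(2,8-dihydroxy-6-methylnaphthalen-1-yl)-3-hydroxy-4-methoxyisoindolin-1-one
Product: 20 (R)-2-[2-(tert-butyldimethylsilyloxy)ethyl]-3'-hydroxy-7-methoxy-7'-methylspiro[isoindoline-1,2'-naphtho[1,8-bc]furan]-3-one, via ortho-quinone methide 19 (not isolated)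
Conditions: TRIP [3,3'-bis(2,4,6-triisopropylphenyl)-1,1'-binaphthyl-2,2'-diyl hydrogen phosphate] (10 mol%, the enantiomer that delivers 20), 4 Å MS, toluene, −20 °C
Reagents that add atoms: none
Why: Chiral phosphoric acid catalysis of the kind used for additions to ortho-quinone methides and to N-acyl ketiminium ions from 3-aryl-3-hydroxyisoindolinones: dehydration gives the planar quinone methide/N-acyliminium species bound to the chiral phosphate, and the peri-hydroxyl adds to one face of the former C3 (closure of ring C), so that the catalyst sets the (R) configuration of the only stereocenter while the silyl ether keeps the side-chain oxygen out of the reaction.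

Step 10
Reactants: 20 (R)-2-[2-(tert-butyldimethylsilyloxy)ethyl]-3'-hydroxy-7-methoxy-7'-methylspiro[isoindoline-1,2'-naphtho[1,8-bc]furan]-3-one
Product: 21 (R)-3'-hydroxy-2-(2-hydroxyethyl)-7-methoxy-7'-methylspiro[isoindoline-1,2'-naphtho[1,8-bc]furan]-3-one (CNP0434366.1)
Conditions: n-Bu4NF/AcOH (1:1), THF, 0 °C
Reagents that add atoms: none
Why: Fluoride-mediated desilylation buffered with acetic acid should free the primary alcohol without strong acid or base, so that the N,O-ketal neither ionises nor ring-opens through the naphtholate and the configuration is retained.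

**Compound list**

1 | 1-[4-(benzyloxy)phenyl]propan-2-one | CC(=O)Cc1ccc(OCc2ccccc2)cc1 | starting material
2 | triethyl phosphonoacetate | CCOC(=O)CP(=O)(OCC)OCC | starting material
3 | ethyl 4-[4-(benzyloxy)phenyl]-3-methylbut-2-enoate (isomer mixture, not isolated) | CCOC(=O)C=C(C)Cc1ccc(OCc2ccccc2)cc1 | intermediate
4 | 4-[4-(benzyloxy)phenyl]-3-methylbut-2-enoic acid (isomer mixture) | OC(=O)C=C(C)Cc1ccc(OCc2ccccc2)cc1 | intermediate
5 | 7-(benzyloxy)-3-methylnaphthalen-1-yl acetate | CC(=O)Oc1cc(C)cc2ccc(OCc3ccccc3)cc12 | intermediate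
6 | 7-hydroxy-3-methylnaphthalen-1-yl acetate | CC(=O)Oc1cc(C)cc2ccc(O)cc12 | intermediate
7 | 2-bromo-6-methoxybenzaldehyde | COc1cccc(Br)c1C=O | starting material
8 | 1,3-oxazolidin-2-one | O=C1NCCO1 | starting material
9 | 8-[(2-bromo-6-methoxyphenyl)(2-oxo-1,3-oxazolidin-3-yl)methyl]-7-hydroxy-3-methylnaphthalen-1-yl acetate (racemic) | CC(=O)Oc1cc(C)cc2ccc(O)c(C(N3CCOC3=O)c3c(Br)cccc3OC)c12 | intermediate
10 | 3-[(2-bromo-6-methoxyphenyl)(2,8-dihydroxy-6-methylnaphthalen-1-yl)methyl]-1,3-oxazolidin-2-one (racemic, not isolated) | COc1cccc(Br)c1C(N2CCOC2=O)c2c(O)ccc3cc(C)cc(O)c23 | intermediate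
11 | 3-{[2,8-bis(benzyloxy)-6-methylnaphthalen-1-yl](2-bromo-6-methoxyphenyl)methyl}-1,3-oxazolidin-2-one (racemic) | COc1cccc(Br)c1C(N2CCOC2=O)c2c(OCc3ccccc3)ccc3cc(C)cc(OCc4ccccc4)c23 | intermediate
12 | 3-{[2,8-bis(benzyloxy)-6-methylnaphthalen-1-yl](2-lithio-6-methoxyphenyl)methyl}-1,3-oxazolidin-2-one (not isolated) | COc1cccc([Li])c1C(N2CCOC2=O)c2c(OCc3ccccc3)ccc3cc(C)cc(OCc4ccccc4)c23 | intermediate
13 | 3-[2,8-bis(benzyloxy)-6-methylnaphthalen-1-yl]-2-(2-lithiooxyethyl)-4-methoxyisoindolin-1-one (not isolated) | COc1cccc2c1C(c1c(OCc3ccccc3)ccc3cc(C)cc(OCc4ccccc4)c13)N(CCO[Li])C2=O | intermediate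
14 | 3-[2,8-bis(benzyloxy)-6-methylnaphthalen-1-yl]-2-[2-(tert-butyldimethylsilyloxy)ethyl]-4-methoxyisoindolin-1-one (racemic) | COc1cccc2c1C(c1c(OCc3ccccc3)ccc3cc(C)cc(OCc4ccccc4)c13)N(CCO[Si](C)(C)C(C)(C)C)C2=O | intermediate
15 | 3-potassio derivative of 14 (C3 carbanion, not isolated) | COc1cccc2c1C([K])(c1c(OCc3ccccc3)ccc3cc(C)cc(OCc4ccccc4)c13)N(CCO[Si](C)(C)C(C)(C)C)C2=O | intermediate
16 | 3-[2,8-bis(benzyloxy)-6-methylnaphthalen-1-yl]-2-[2-(tert-butyldimethylsilyloxy)ethyl]-3-hydroperoxy-4-methoxyisoindolin-1-one (not isolated) | COc1cccc2c1C(OO)(c1c(OCc3ccccc3)ccc3cc(C)cc(OCc4ccccc4)c13)N(CCO[Si](C)(C)C(C)(C)C)C2=O | intermediate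
17 | 3-[2,8-bis(benzyloxy)-6-methylnaphthalen-1-yl]-2-[2-(tert-butyldimethylsilyloxy)ethyl]-3-hydroxy-4-methoxyisoindolin-1-one (racemic) | COc1cccc2c1C(O)(c1c(OCc3ccccc3)ccc3cc(C)cc(OCc4ccccc4)c13)N(CCO[Si](C)(C)C(C)(C)C)C2=O | intermediate
18 | 2-[2-(tert-butyldimethylsilyloxy)ethyl]-3-(2,8-dihydroxy-6-methylnaphthalen-1-yl)-3-hydroxy-4-methoxyisoindolin-1-one (racemic) | COc1cccc2c1C(O)(c1c(O)ccc3cc(C)cc(O)c13)N(CCO[Si](C)(C)C(C)(C)C)C2=O | intermediate
19 | 2-[2-(tert-butyldimethylsilyloxy)ethyl]-3-(8-hydroxy-6-methyl-2-oxonaphthalen-1(2H)-ylidene)-4-methoxyisoindolin-1-one (ortho-quinone methide, not isolated) | COc1cccc2c1C(=C3C(=O)C=Cc4cc(C)cc(O)c34)N(CCO[Si](C)(C)C(C)(C)C)C2=O | intermediate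
20 | (R)-2-[2-(tert-butyldimethylsilyloxy)ethyl]-3'-hydroxy-7-methoxy-7'-methylspiro[isoindoline-1,2'-naphtho[1,8-bc]furan]-3-one | COc1cccc2c1[C@@]1(Oc3cc(C)cc4ccc(O)c1c34)N(CCO[Si](C)(C)C(C)(C)C)C2=O | intermediate
21 | (R)-3'-hydroxy-2-(2-hydroxyethyl)-7-methoxy-7'-methylspiro[isoindoline-1,2'-naphtho[1,8-bc]furan]-3-one (CNP0434366.1) | COc1cccc2c1[C@@]1(Oc3cc(C)cc4ccc(O)c1c34)N(CCO)C2=O | target

**Step count and weak points**

Total step count: 10. Longest linear sequence: 10 steps (1 to 21); 2, 7 and 8 enter as bought reagents.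

Steps most likely to fail:

1. Step 9. Facial discrimination in the closure of ring C may be weak, an uncatalysed cyclisation of 18 may compete, or the product ketal may re-ionise under the acid and lose enantiomeric purity. The fallback sets out from 18. It is cyclised with an achiral acid (TsOH·H2O cat., CH2Cl2, 0 °C) to the racemic silyl-protected spiroketal F1. The enantiomers are then separated by preparative chromatography on a chiral stationary phase (polysaccharide column, supercritical CO2/MeOH), which removes the (S)-configured silyl-protected spiroketal F2. The route is rejoined at 20.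

2. Step 4. Carbon–carbon bond formation at the peri-flanked C8 with a 2,6-disubstituted aldehyde may be slow, so that condensation of aldehyde and carbamate alone or loss of the acetate takes over. The fallback sets out from 7 and 8. They are condensed with benzenesulfinic acid (PhSO2H, CH2Cl2, MgSO4, rt) to the α-amido sulfone 3-[(benzenesulfonyl)(2-bromo-6-methoxyphenyl)methyl]-1,3-oxazolidin-2-one F3. This preformed N-acyliminium precursor is ionised with TiCl4 (CH2Cl2, −78 °C → 0 °C) in the presence of naphthol 6, whose titanium naphtholate directs the Friedel–Crafts amidoalkylation to the ortho carbon C8. The route is rejoined at 9.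

3. Step 7. Deprotonation at the crowded C3–H may be sluggish, or the carbanion may be over-oxidised. The fallback sets out from 14 and moves the oxidation to the naphthol. Hydrogenolysis (H2, Pd/C, EtOAc) gives the debenzylated lactam 2-[2-(tert-butyldimethylsilyloxy)ethyl]-3-(2,8-dihydroxy-6-methylnaphthalen-1-yl)-4-methoxyisoindolin-1-one F4. Two-electron oxidation of its 2-naphthol unit with Ag2O (CH2Cl2, rt) gives the ortho-quinone methide 19 directly. This is cyclised with the phosphoric acid of step 9, so the route is rejoined at 19 and then 20, bypassing 17 and 18.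

Further compounds
F1 | step 9 | racemic 2-[2-(tert-butyldimethylsilyloxy)ethyl]-3'-hydroxy-7-methoxy-7'-methylspiro[isoindoline-1,2'-naphtho[1,8-bc]furan]-3-one | COc1cccc2c1C1(Oc3cc(C)cc4ccc(O)c1c34)N(CCO[Si](C)(C)C(C)(C)C)C2=O
F2 | step 9 | (S)-2-[2-(tert-butyldimethylsilyloxy)ethyl]-3'-hydroxy-7-methoxy-7'-methylspiro[isoindoline-1,2'-naphtho[1,8-bc]furan]-3-one | COc1cccc2c1[C@]1(Oc3cc(C)cc4ccc(O)c1c34)N(CCO[Si](C)(C)C(C)(C)C)C2=O
F3 | step 4 | 3-[(benzenesulfonyl)(2-bromo-6-methoxyphenyl)methyl]-1,3-oxazolidin-2-one | COc1cccc(Br)c1C(N1CCOC1=O)S(=O)(=O)c1ccccc1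
F4 | step 7 | 2-[2-(tert-butyldimethylsilyloxy)ethyl]-3-(2,8-dihydroxy-6-methylnaphthalen-1-yl)-4-methoxyisoindolin-1-one | COc1cccc2c1C(c1c(O)ccc3cc(C)cc(O)c13)N(CCO[Si](C)(C)C(C)(C)C)C2=O
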